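Gymcononopin D is achiral; its one strategic element is the unbranched Cα–Cβ tether that links C1 of the dimethoxy ring A (adjacent to the benzyl-bearing C2) to C1 of the 3-hydroxyphenyl ring B. Because both ends of this bridge are sp2 aryl carbons, it is traced back to an alkyne and both aryl–alkynyl bonds are cut together. Propiolic acid supplies the two carbons: in one pot its C–H terminus is arylated by the ring-B iodide and its CO2H terminus is replaced by ring A through decarboxylative coupling with the precursor, a 2-benzyl-3,5-dimethoxy aryl bromide carrying the ring-C benzyl ether. One hydrogenation then finishes the synthesis.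

Key step: step 3

Assumption: the target has no stereocentre or other stereogenic element, so "single enantiomer" is read as the constitution drawn; the only stereocentre on the route (carbinol 5, racemic) is erased in step 2. All five starting materials are taken as purchasable.

Step 1
Reactants: 1 1-(benzyloxy)-4-bromobenzene; 2 2-bromo-4,6-dimethoxybenzaldehyde
Product: 5 rac-[4-(benzyloxy)phenyl](2-bromo-4,6-dimethoxyphenyl)methanol, via [4-(benzyloxy)phenyl]magnesium bromide 3 (not isolated), via bromomagnesium diarylmethanolate 4 (not isolated)
Conditions: 1, Mg, I2 (cat.), THF, reflux; then 2, THF, 0 °C to rt; sat. aq NH4Cl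
Reagents that add atoms: none
Why: Grignard addition: aryl Grignard 3, formed by magnesium insertion into the C–Br bond of 1, should add to the aldehyde of 2 far faster than it exchanges with the aryl bromide, and the carbinol stereocentre forms as a racemate, which is harmless because step 2 turns that carbon into CH2.

Step 2
Reactants: 5 rac-[4-(benzyloxy)phenyl](2-bromo-4,6-dimethoxyphenyl)methanol
Product: 6 2-[4-(benzyloxy)benzyl]-1-bromo-3,5-dimethoxybenzene
Conditions: Et3SiH (3 equiv), TFA (5 equiv), CH2Cl2, 0 °C
Reagents that add atoms: none
Why: Ionic hydrogenation (silane–acid deoxygenation): the doubly benzylic alcohol should ionise in TFA to a diarylmethyl cation stabilised by the ortho- and para-methoxy groups of ring A and by the para-benzyloxy group, and hydride transfer from Et3SiH gives the CH2 link while the aryl bromide, methyl ethers and benzyl ether are untouched at 0 °C.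

Step 3
Reactants: 7 propiolic acid; 8 1-(benzyloxy)-3-iodobenzene; 6 2-[4-(benzyloxy)benzyl]-1-bromo-3,5-dimethoxybenzene
Product: 10 2-[4-(benzyloxy)benzyl]-1-{[3-(benzyloxy)phenyl]ethynyl}-3,5-dimethoxybenzene, via DBU-H+ 3-[3-(benzyloxy)phenyl]prop-2-ynoate 9 (not isolated)
Conditions: 7 + 8, Pd(PPh3)2Cl2 (5 mol %), dppb (10 mol %), DBU (2.5 equiv), degassed DMSO, rt, no copper; then 6, 100 °C
Reagents that add atoms: none
Why: Copper-free Sonogashira coupling comes first: Pd(0) inserts into the C–I bond of 8 at room temperature, the DBU salt of 7 is palladated at its acetylenic C–H, and reductive elimination gives arylpropiolate 9 with the carboxylate still in place. On heating, Pd(0) inserts into the C–Br bond of 6, the carboxylate of 9 binds to the arylpalladium(II) bromide and loses CO2 to give an aryl(alkynyl)palladium species, and reductive elimination forms the second aryl–alkynyl bond of 10. The closest known reaction type is the one-pot Sonogashira/decarboxylative alkynylation of propiolic acid with an aryl iodide followed by an aryl bromide, which gives unsymmetrical diarylalkynes. No ring is closed and no stereocentre is formed. The selectivity needed is the order in which the two aryl groups are attached; it is secured by the large rate gap between C–I and C–Br oxidative addition at room temperature, by leaving out copper so that CO2 is not lost early, and by adding 6 only before the temperature is raised. The ortho benzyl group of 6 should be tolerated because the incoming alkynyl unit is linear and the bromide lies meta to both methoxy groups, so oxidative addition is not electronically slowed; any 9 that merely protodecarboxylates gives a terminal alkyne that should still couple with 6 under the same Pd/DBU conditions.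

Step 4
Reactants: 10 2-[4-(benzyloxy)benzyl]-1-{[3-(benzyloxy)phenyl]ethynyl}-3,5-dimethoxybenzene
Product: 11 Gymcononopin D, 3-{2-[2-(4-hydroxybenzyl)-3,5-dimethoxyphenyl]ethyl}phenol
Conditions: H2 (1 atm), 10% Pd/C, EtOAc–MeOH (1:1), rt
Reagents that add atoms: none
Why: Heterogeneous catalytic hydrogenation: Pd/C should saturate the diarylalkyne to the CH2CH2 bridge and in the same operation hydrogenolyse both O-benzyl ethers to the phenols, while the aryl methyl ethers, the diarylmethane CH2 and the arenes are inert under a balloon of hydrogen at room temperature; no stereocentre is present.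

Compound list
1 | 1-(benzyloxy)-4-bromobenzene | Brc1ccc(OCc2ccccc2)cc1 | starting material
2 | 2-bromo-4,6-dimethoxybenzaldehyde | COc1cc(Br)c(C=O)c(OC)c1 | starting material
3 | [4-(benzyloxy)phenyl]magnesium bromide | Br[Mg]c1ccc(OCc2ccccc2)cc1 | intermediate (not isolated)
4 | bromomagnesium [4-(benzyloxy)phenyl](2-bromo-4,6-dimethoxyphenyl)methanolate, racemic | COc1cc(Br)c(C(O[Mg]Br)c2ccc(OCc3ccccc3)cc2)c(OC)c1 | intermediate (not isolated)
5 | rac-[4-(benzyloxy)phenyl](2-bromo-4,6-dimethoxyphenyl)methanol | COc1cc(Br)c(C(O)c2ccc(OCc3ccccc3)cc2)c(OC)c1 | intermediate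
6 | 2-[4-(benzyloxy)benzyl]-1-bromo-3,5-dimethoxybenzene | COc1cc(Br)c(Cc2ccc(OCc3ccccc3)cc2)c(OC)c1 | intermediate
7 | propiolic acid | C#CC(=O)O | starting material
8 | 1-(benzyloxy)-3-iodobenzene | Ic1cccc(OCc2ccccc2)c1 | starting material
9 | DBU-H+ 3-[3-(benzyloxy)phenyl]prop-2-ynoate | [O-]C(=O)C#Cc1cccc(OCc2ccccc2)c1.C1CCC2=[NH+]CCCN2CC1 | intermediate (not isolated)
10 | 2-[4-(benzyloxy)benzyl]-1-{[3-(benzyloxy)phenyl]ethynyl}-3,5-dimethoxybenzene | COc1cc(C#Cc2cccc(OCc3ccccc3)c2)c(Cc2ccc(OCc3ccccc3)cc2)c(OC)c1 | intermediate
11 | Gymcononopin D, 3-{2-[2-(4-hydroxybenzyl)-3,5-dimethoxyphenyl]ethyl}phenol | COc1cc(CCc2cccc(O)c2)c(Cc2ccc(O)cc2)c(OC)c1 | target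

Total step count: 4. Longest linear sequence: 4 steps (2 → 5 → 6 → 10 → 11).

Steps most likely to fail

1. Step 3. The propiolate may lose CO2 before the bromide is engaged, which would scramble the order of arylation towards symmetrical diarylalkyne, or oxidative addition at the ortho-substituted bromide may be too slow to keep pace with decarboxylation. The fallback sets out from bromide 6 and comes back at alkyne 10, attaching the two carbons stepwise. Sonogashira coupling of 6 with ethynyltrimethylsilane (Pd(PPh3)2Cl2, CuI, Et3N, 80 °C) should give ({2-[4-(benzyloxy)benzyl]-3,5-dimethoxyphenyl}ethynyl)trimethylsilane F1. Desilylation with K2CO3 in MeOH would then give 2-[4-(benzyloxy)benzyl]-1-ethynyl-3,5-dimethoxybenzene F2. A room-temperature Pd/Cu Sonogashira coupling of F2 with iodide 8 would deliver 10.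

2. Step 2. The long-lived diarylmethyl cation may alkylate another electron-rich arene (Friedel–Crafts self-condensation) or the acid may strip the benzyl ether before hydride transfer. The fallback sets out from aldehyde 2 and comes back at bromide 6, avoiding both the carbinol and any cation. Condensation of 2 with p-toluenesulfonyl hydrazide (MeOH, rt) should give N'-[(E)-(2-bromo-4,6-dimethoxyphenyl)methylidene]-4-methylbenzenesulfonohydrazide F3. Heating F3 with commercial 4-(benzyloxy)phenylboronic acid and K2CO3 in dioxane at 110 °C is the metal-free reductive coupling of a tosylhydrazone with a boronic acid: Bamford–Stevens generation of the aryldiazomethane, 1,2-aryl shift from boron, then protodeboronation. It should give 6 directly with the aryl bromide untouched.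

3. Step 4. Hydrogenation and hydrogenolysis may stall through catalyst poisoning by traces of DMSO or phosphine carried over from step 3, leaving partly reduced or partly debenzylated material. The fallback sets out from alkyne 10 and comes back at target 11, separating the two events without a metal catalyst. Diimide generated from p-toluenesulfonyl hydrazide and NaOAc (THF–H2O, reflux) should saturate the alkyne to 2-[4-(benzyloxy)benzyl]-1-{2-[3-(benzyloxy)phenyl]ethyl}-3,5-dimethoxybenzene F4. BCl3 with pentamethylbenzene as cation scavenger (CH2Cl2, −78 °C) would then remove both benzyl ethers and leave the methyl ethers in place, giving 11.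

Further compounds
F1 | step 3 | ({2-[4-(benzyloxy)benzyl]-3,5-dimethoxyphenyl}ethynyl)trimethylsilane | COc1cc(C#C[Si](C)(C)C)c(Cc2ccc(OCc3ccccc3)cc2)c(OC)c1
F2 | step 3 | 2-[4-(benzyloxy)benzyl]-1-ethynyl-3,5-dimethoxybenzene | COc1cc(C#C)c(Cc2ccc(OCc3ccccc3)cc2)c(OC)c1
F3 | step 2 | N'-[(E)-(2-bromo-4,6-dimethoxyphenyl)methylidene]-4-methylbenzenesulfonohydrazide | COc1cc(Br)c(/C=N/NS(=O)(=O)c2ccc(C)cc2)c(OC)c1
F4 | step 4 | 2-[4-(benzyloxy)benzyl]-1-{2-[3-(benzyloxy)phenyl]ethyl}-3,5-dimethoxybenzene | COc1cc(CCc2cccc(OCc3ccccc3)c2)c(Cc2ccc(OCc3ccccc3)cc2)c(OC)c1
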